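**Retrosynthetic overview**
1. The last C–C bond is the aroyl C–aryl bond: the target comes from hydrogenolysis and carbinol oxidation of the adduct of an aryl-cerium (from an iodoarene that already carries the 4-hydroxy-2-pyranone, fragment 2) with a protected tetralone-4-carbaldehyde (fragment 1).
2. Fragment 1: the carbocyclic ring of the tetralone is closed by intramolecular Friedel–Crafts acylation; C3 and C4 come from Sharpless epoxidation of a (Z)-allylic alcohol and invertive epoxide opening by an aryl Grignard/copper reagent.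
3. Fragment 2: the pyranone is closed by lactonisation of a 3,5-diketo ester (arylacetic Weinreb amide plus acetoacetate dianion); the iodine comes from ring iodination.
4. Both benzene rings come from one block, 1,3-bis(benzyloxy)-5-bromobenzene (3-bromophenol, C–H borylation/oxidation, benzylation).
5. Ring order: the benzene rings are bought; the tetralone carbocycle (fragment 1) and the pyranone (fragment 2) are built in parallel, then the fragments are joined.

Assumption: one-carbon and protecting-group donors (ClCO2Me, MeLi, BnBr, BnOCH2Cl, silyl chlorides) are treated as reagents; the carbon skeleton comes from 3-bromophenol, but-3-yn-1-ol, ethyl bromoacetate and methyl acetoacetate.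

**Aryl building block**

Step 1
Reactants: 1 3-bromophenol
Product: 2 (3-bromophenoxy)tri(propan-2-yl)silane
Conditions: i-Pr3SiCl, imidazole, DMF, 25 °C
Reagents that add atoms: chlorotri(propan-2-yl)silane, CC(C)[Si](Cl)(C(C)C)C(C)C
Why: Silyl ether formation; the bulky silyl group shields both C–H bonds next to oxygen for the borylation that follows.

Step 2
Reactants: 2 (3-bromophenoxy)tri(propan-2-yl)silane
Product: 4 3-bromo-5-{[tri(propan-2-yl)silyl]oxy}phenol, via arylboronate 3 (not isolated)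
Conditions: [Ir(OMe)(cod)]2 (1.5 mol %), 4,4'-di-tert-butyl-2,2'-bipyridine (3 mol %), B2pin2 (1.0 equiv), THF, 80 °C; then KHSO5 (Oxone), acetone/H2O, 25 °C
Reagents that add atoms: potassium peroxymonosulfate, [K+].[O-]S(=O)(=O)OO
Why: Sterically governed iridium-catalysed C–H borylation takes the only ring hydrogen without an ortho substituent, and peroxymonosulfate oxidises the C–B bond to C–OH.

Step 3
Reactants: 4 3-bromo-5-{[tri(propan-2-yl)silyl]oxy}phenol
Product: 5 5-bromobenzene-1,3-diol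
Conditions: Bu4NF, THF, 0 °C; H2O
Reagents that add atoms: none
Why: Fluoride cleavage of the aryl silyl ether (desilylation).

Step 4
Reactants: 5 5-bromobenzene-1,3-diol
Product: 6 1,3-bis(benzyloxy)-5-bromobenzene
Conditions: BnBr (2.2 equiv), K2CO3, DMF, 25 °C
Reagents that add atoms: benzyl bromide, BrCc1ccccc1
Why: Double Williamson ether synthesis; the benzyl ethers survive every later step and leave by neutral hydrogenolysis at the end.

**Fragment 1 (tetralone aldehyde 22)**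

Step 5
Reactants: 7 but-3-yn-1-ol
Product: 8 tert-butyl(but-3-yn-1-yloxy)dimethylsilane
Conditions: t-BuMe2SiCl, imidazole, CH2Cl2, 0 to 25 °C
Reagents that add atoms: tert-butyl(chloro)dimethylsilane, CC(C)(C)[Si](C)(C)Cl
Why: Silyl protection of the primary alcohol that later becomes the tetralone carbonyl carbon.

Step 6
Reactants: 8 tert-butyl(but-3-yn-1-yloxy)dimethylsilane
Product: 10 methyl 5-[(tert-butyldimethylsilyl)oxy]pent-2-ynoate, via lithium acetylide 9 (not isolated)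
Conditions: n-BuLi, THF, −78 °C; ClCO2Me, −78 to 0 °C
Reagents that add atoms: methyl chloroformate, COC(=O)Cl
Why: Acylation of a lithium acetylide with a chloroformate gives the ynoate.

Step 7
Reactants: 10 methyl 5-[(tert-butyldimethylsilyl)oxy]pent-2-ynoate
Product: 11 methyl (2Z)-5-[(tert-butyldimethylsilyl)oxy]-3-methylpent-2-enoate
Conditions: MeLi (2.4 equiv), CuI (1.2 equiv), THF, 0 to −78 °C; then 10, −78 °C; MeOH, −78 °C
Reagents that add atoms: methyllithium, C[Li] (delivered as lithium dimethylcuprate, [Li+].C[Cu-]C)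
Why: Syn carbocupration of the ynoate and protonation with retention at −78 °C put methyl and hydrogen cis, so the chain and the ester are cis (Z).

Step 8
Reactants: 11 methyl (2Z)-5-[(tert-butyldimethylsilyl)oxy]-3-methylpent-2-enoate
Product: 12 (2Z)-5-[(tert-butyldimethylsilyl)oxy]-3-methylpent-2-en-1-ol
Conditions: i-Bu2AlH (2.5 equiv), CH2Cl2, −78 °C; H2O
Reagents that add atoms: none
Why: Hydride reduction of the ester to the allylic alcohol; the alkene geometry is not touched.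

Step 9
Reactants: 12 (2Z)-5-[(tert-butyldimethylsilyl)oxy]-3-methylpent-2-en-1-ol
Product: 13 [(2S,3R)-3-{2-[(tert-butyldimethylsilyl)oxy]ethyl}-3-methyloxiran-2-yl]methanol
Conditions: Ti(OiPr)4 (10 mol %), L-(+)-diethyl tartrate (12 mol %), t-BuOOH, 4 Å sieves, CH2Cl2, −20 °C
Reagents that add atoms: tert-butyl hydroperoxide, CC(C)(C)OO
Why: Sharpless asymmetric epoxidation; with L-(+)-tartrate a (Z)-3,3-disubstituted allylic alcohol gives the (2S,3R)-epoxide (as nerol does), which fixes the tertiary C–O centre in its final sense and the neighbouring centre in the sense that is inverted in step 10.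

Step 10
Reactants: 13 [(2S,3R)-3-{2-[(tert-butyldimethylsilyl)oxy]ethyl}-3-methyloxiran-2-yl]methanol; 6 1,3-bis(benzyloxy)-5-bromobenzene
Product: 15 (2R,3R)-2-[3,5-bis(benzyloxy)phenyl]-5-[(tert-butyldimethylsilyl)oxy]-3-methylpentane-1,3-diol, via aryl Grignard reagent 14 (not isolated)
Conditions: 6, Mg, THF, 40 °C (gives 14); 13, i-PrMgCl (1.0 equiv), THF, −30 °C; then 14 (1.5 equiv), CuI (10 mol %), −30 to 0 °C; aq. NH4Cl
Reagents that add atoms: none
Why: Copper-catalysed Grignard opening of the 2,3-epoxy alcohol is an SN2 attack at the secondary epoxide carbon (the tertiary one is blocked) with inversion, so the aryl-bearing carbon becomes R while the tertiary carbinol keeps R.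

Step 11
Reactants: 15 (2R,3R)-2-[3,5-bis(benzyloxy)phenyl]-5-[(tert-butyldimethylsilyl)oxy]-3-methylpentane-1,3-diol
Product: 16 (2R,3R)-2-[3,5-bis(benzyloxy)phenyl]-5-[(tert-butyldimethylsilyl)oxy]-1-[(tert-butyldiphenylsilyl)oxy]-3-methylpentan-3-ol
Conditions: t-BuPh2SiCl, imidazole, CH2Cl2, 0 °C
Reagents that add atoms: tert-butyl(chloro)diphenylsilane, CC(C)(C)[Si](Cl)(c1ccccc1)c1ccccc1
Why: Selective silylation of the primary over the tertiary alcohol with an acid-stable silyl group.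

Step 12
Reactants: 16 (2R,3R)-2-[3,5-bis(benzyloxy)phenyl]-5-[(tert-butyldimethylsilyl)oxy]-1-[(tert-butyldiphenylsilyl)oxy]-3-methylpentan-3-ol
Product: 17 (2R,3R)-3-[(benzyloxy)methoxy]-2-[3,5-bis(benzyloxy)phenyl]-5-[(tert-butyldimethylsilyl)oxy]-1-[(tert-butyldiphenylsilyl)oxy]-3-methylpentane
Conditions: BnOCH2Cl, i-Pr2NEt, Bu4NI (10 mol %), CH2Cl2, 40 °C
Reagents that add atoms: benzyl chloromethyl ether, ClCOCc1ccccc1
Why: O-alkylation of the tertiary alcohol to its benzyloxymethyl acetal under non-basic conditions (no silyl migration), a mask that is removed later by hydrogenolysis.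

Step 13
Reactants: 17 (2R,3R)-3-[(benzyloxy)methoxy]-2-[3,5-bis(benzyloxy)phenyl]-5-[(tert-butyldimethylsilyl)oxy]-1-[(tert-butyldiphenylsilyl)oxy]-3-methylpentane
Product: 18 (3R,4R)-3-[(benzyloxy)methoxy]-4-[3,5-bis(benzyloxy)phenyl]-5-[(tert-butyldiphenylsilyl)oxy]-3-methylpentanoic acid
Conditions: CrO3, H2SO4, H2O, acetone, 0 °C
Reagents that add atoms: water, O
Why: Jones oxidation; the aqueous acid cleaves only the primary tert-butyldimethylsilyl ether (the diphenyl analogue is far more acid-stable) and hexavalent chromium takes the freed alcohol to the acid.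

Step 14
Reactants: 18 (3R,4R)-3-[(benzyloxy)methoxy]-4-[3,5-bis(benzyloxy)phenyl]-5-[(tert-butyldiphenylsilyl)oxy]-3-methylpentanoic acid
Product: 20 (3R,4R)-3-[(benzyloxy)methoxy]-6,8-bis(benzyloxy)-4-{[(tert-butyldiphenylsilyl)oxy]methyl}-3-methyl-3,4-dihydronaphthalen-1(2H)-one, via mixed anhydride 19 (not isolated)
Conditions: (CF3CO)2O (2 equiv), CH2Cl2, 0 °C, 30 min
Reagents that add atoms: none
Why: Intramolecular Friedel–Crafts acylation through the mixed anhydride; the two ring positions ortho to the side chain are equivalent and activated by both benzyloxy groups, and a six-membered ring forms without touching the stereocentres.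

Step 15
Reactants: 20 (3R,4R)-3-[(benzyloxy)methoxy]-6,8-bis(benzyloxy)-4-{[(tert-butyldiphenylsilyl)oxy]methyl}-3-methyl-3,4-dihydronaphthalen-1(2H)-one
Product: 21 (3R,4R)-3-[(benzyloxy)methoxy]-6,8-bis(benzyloxy)-4-(hydroxymethyl)-3-methyl-3,4-dihydronaphthalen-1(2H)-one
Conditions: Bu4NF, AcOH (1:1), THF, 25 °C
Reagents that add atoms: none
Why: Buffered fluoride desilylation, kept non-basic so that the β-alkoxy ketone does not eliminate.

Step 16
Reactants: 21 (3R,4R)-3-[(benzyloxy)methoxy]-6,8-bis(benzyloxy)-4-(hydroxymethyl)-3-methyl-3,4-dihydronaphthalen-1(2H)-one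
Product: 22 (1S,2R)-2-[(benzyloxy)methoxy]-5,7-bis(benzyloxy)-2-methyl-4-oxo-1,2,3,4-tetrahydronaphthalene-1-carbaldehyde
Conditions: Dess–Martin periodinane, CH2Cl2, 0 °C; used at once
Reagents that add atoms: none
Why: Dess–Martin oxidation of the primary alcohol under neutral conditions leaves the epimerisable α-centre alone (the descriptor changes from R to S only because the substituent priority changes).

**Fragment 2 (iodo pyranone 31)**

Step 17
Reactants: 6 1,3-bis(benzyloxy)-5-bromobenzene; 23 ethyl bromoacetate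
Product: 25 ethyl [3,5-bis(benzyloxy)phenyl]acetate, via Reformatsky reagent 24 (not isolated)
Conditions: 23, Zn, THF, 40 °C (gives 24); then 6, Pd(dba)2 (2 mol %), XPhos (4 mol %), THF, 65 °C
Reagents that add atoms: none
Why: Palladium-catalysed α-arylation of a zinc ester enolate (Negishi-type coupling of a Reformatsky reagent).

Step 18
Reactants: 25 ethyl [3,5-bis(benzyloxy)phenyl]acetate
Product: 26 2-[3,5-bis(benzyloxy)phenyl]-N-methoxy-N-methylacetamide
Conditions: MeNH(OMe)·HCl, i-PrMgCl, THF, −20 to 0 °C; aq. NH4Cl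
Reagents that add atoms: N,O-dimethylhydroxylamine hydrochloride, CNOC.Cl
Why: Aminolysis of the ester by the magnesium amide gives the Weinreb amide.

Step 19
Reactants: 26 2-[3,5-bis(benzyloxy)phenyl]-N-methoxy-N-methylacetamide
Product: 27 2-[3,5-bis(benzyloxy)-2-iodophenyl]-N-methoxy-N-methylacetamide
Conditions: N-iodosuccinimide (1.05 equiv), CF3CO2H (10 mol %), MeCN, 0 °C
Reagents that add atoms: N-iodosuccinimide, O=C1CCC(=O)N1I
Why: Electrophilic aromatic iodination goes ortho to the side chain (para to one ether, ortho to the other), because the position between the two ethers is the more hindered one.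

Step 20
Reactants: 27 2-[3,5-bis(benzyloxy)-2-iodophenyl]-N-methoxy-N-methylacetamide; 28 methyl 3-oxobutanoate
Product: 30 methyl 6-[3,5-bis(benzyloxy)-2-iodophenyl]-3,5-dioxohexanoate, via acetoacetate dianion 29 (not isolated)
Conditions: 28, NaH, THF, 0 °C; n-BuLi, 0 °C (gives 29); then 27, −78 to 0 °C; aq. HCl
Reagents that add atoms: none
Why: γ-Acylation of the Weiler dianion by the Weinreb amide, whose chelated adduct stops over-addition; no free alkyllithium is left to attack the aryl iodide.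

Step 21
Reactants: 30 methyl 6-[3,5-bis(benzyloxy)-2-iodophenyl]-3,5-dioxohexanoate
Product: 31 6-{[3,5-bis(benzyloxy)-2-iodophenyl]methyl}-4-hydroxy-2H-pyran-2-one
Conditions: DBU, toluene, 80 °C; then aq. HCl
Reagents that add atoms: none
Why: Base-promoted lactonisation of the 3,5-diketo ester (enol oxygen onto the ester) gives the 4-hydroxy-2-pyranone.

**Union and end game**

Step 22
Reactants: 31 6-{[3,5-bis(benzyloxy)-2-iodophenyl]methyl}-4-hydroxy-2H-pyran-2-one; 22 (1S,2R)-2-[(benzyloxy)methoxy]-5,7-bis(benzyloxy)-2-methyl-4-oxo-1,2,3,4-tetrahydronaphthalene-1-carbaldehyde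
Product: 35 (3R,4R)-3-[(benzyloxy)methoxy]-6,8-bis(benzyloxy)-4-[{2,4-bis(benzyloxy)-6-[(4-hydroxy-2-oxo-2H-pyran-6-yl)methyl]phenyl}(hydroxy)methyl]-3-methyl-3,4-dihydronaphthalen-1(2H)-one (both carbinol epimers), via sodium pyranonate 32 (not isolated), via aryllithium 33 (not isolated), via arylcerium 34 (not isolated)
Conditions: 31 (1.3 equiv), NaH (1.05 equiv per 31), THF, 0 °C; t-BuLi (2.1 equiv), −78 °C; CeCl3 (1.2 equiv), −78 °C; then 22, −78 to −40 °C; aq. NH4Cl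
Reagents that add atoms: none
Why: The acidic pyranone OH is masked as its sodium salt, iodine–lithium exchange and transmetalation to cerium give a weakly basic aryl nucleophile, and its 1,2-addition prefers the aldehyde over the hindered tetralone ketone; the new carbinol centre is not controlled and is removed in step 23.

Step 23
Reactants: 35 (3R,4R)-3-[(benzyloxy)methoxy]-6,8-bis(benzyloxy)-4-[{2,4-bis(benzyloxy)-6-[(4-hydroxy-2-oxo-2H-pyran-6-yl)methyl]phenyl}(hydroxy)methyl]-3-methyl-3,4-dihydronaphthalen-1(2H)-one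
Product: 36 (3R,4S)-3-[(benzyloxy)methoxy]-6,8-bis(benzyloxy)-4-{2,4-bis(benzyloxy)-6-[(4-hydroxy-2-oxo-2H-pyran-6-yl)methyl]benzoyl}-3-methyl-3,4-dihydronaphthalen-1(2H)-one
Conditions: Dess–Martin periodinane, CH2Cl2, 0 to 25 °C
Reagents that add atoms: none
Why: Dess–Martin oxidation of the benzylic carbinol to the diaryl-type ketone; no base is present, so C4 keeps its configuration (now S by priority).

Step 24
Reactants: 36 (3R,4S)-3-[(benzyloxy)methoxy]-6,8-bis(benzyloxy)-4-{2,4-bis(benzyloxy)-6-[(4-hydroxy-2-oxo-2H-pyran-6-yl)methyl]benzoyl}-3-methyl-3,4-dihydronaphthalen-1(2H)-one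
Product: 37 (3R,4S)-4-{2,4-dihydroxy-6-[(4-hydroxy-2-oxo-2H-pyran-6-yl)methyl]benzoyl}-3,6,8-trihydroxy-3-methyl-3,4-dihydronaphthalen-1(2H)-one
Conditions: H2 (1 atm), Pd/C (10 %), EtOAc/MeOH, 25 °C; stopped at full debenzylation
Reagents that add atoms: none
Why: Catalytic hydrogenolysis removes the four aryl benzyl ethers and the benzyloxymethyl group (its hemiformal loses formaldehyde) under neutral conditions that spare the dehydration-prone β-hydroxy ketone.

**Compound list**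
1 | 3-bromophenol | Oc1cccc(Br)c1 | starting material
2 | (3-bromophenoxy)tri(propan-2-yl)silane | CC(C)[Si](Oc1cccc(Br)c1)(C(C)C)C(C)C | intermediate
3 | 2-(3-bromo-5-{[tri(propan-2-yl)silyl]oxy}phenyl)-4,4,5,5-tetramethyl-1,3,2-dioxaborolane | CC(C)[Si](Oc1cc(Br)cc(B2OC(C)(C)C(C)(C)O2)c1)(C(C)C)C(C)C | intermediate
4 | 3-bromo-5-{[tri(propan-2-yl)silyl]oxy}phenol | CC(C)[Si](Oc1cc(O)cc(Br)c1)(C(C)C)C(C)C | intermediate
5 | 5-bromobenzene-1,3-diol | Oc1cc(O)cc(Br)c1 | intermediate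
6 | 1,3-bis(benzyloxy)-5-bromobenzene | Brc1cc(OCc2ccccc2)cc(OCc2ccccc2)c1 | intermediate
7 | but-3-yn-1-ol | OCCC#C | starting material
8 | tert-butyl(but-3-yn-1-yloxy)dimethylsilane | CC(C)(C)[Si](C)(C)OCCC#C | intermediate
9 | {4-[(tert-butyldimethylsilyl)oxy]but-1-yn-1-yl}lithium | [Li]C#CCCO[Si](C)(C)C(C)(C)C | intermediate
10 | methyl 5-[(tert-butyldimethylsilyl)oxy]pent-2-ynoate | COC(=O)C#CCCO[Si](C)(C)C(C)(C)C | intermediate
11 | methyl (2Z)-5-[(tert-butyldimethylsilyl)oxy]-3-methylpent-2-enoate | COC(=O)/C=C(C)\CCO[Si](C)(C)C(C)(C)C | intermediate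
12 | (2Z)-5-[(tert-butyldimethylsilyl)oxy]-3-methylpent-2-en-1-ol | OC/C=C(C)\CCO[Si](C)(C)C(C)(C)C | intermediate
13 | [(2S,3R)-3-{2-[(tert-butyldimethylsilyl)oxy]ethyl}-3-methyloxiran-2-yl]methanol | OC[C@@H]1O[C@]1(C)CCO[Si](C)(C)C(C)(C)C | intermediate
14 | [3,5-bis(benzyloxy)phenyl]magnesium bromide | Br[Mg]c1cc(OCc2ccccc2)cc(OCc2ccccc2)c1 | intermediate
15 | (2R,3R)-2-[3,5-bis(benzyloxy)phenyl]-5-[(tert-butyldimethylsilyl)oxy]-3-methylpentane-1,3-diol | OC[C@@H](c1cc(OCc2ccccc2)cc(OCc2ccccc2)c1)[C@](C)(O)CCO[Si](C)(C)C(C)(C)C | intermediate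
16 | (2R,3R)-2-[3,5-bis(benzyloxy)phenyl]-5-[(tert-butyldimethylsilyl)oxy]-1-[(tert-butyldiphenylsilyl)oxy]-3-methylpentan-3-ol | CC(C)(C)[Si](OC[C@@H](c1cc(OCc2ccccc2)cc(OCc2ccccc2)c1)[C@](C)(O)CCO[Si](C)(C)C(C)(C)C)(c1ccccc1)c1ccccc1 | intermediate
17 | (2R,3R)-3-[(benzyloxy)methoxy]-2-[3,5-bis(benzyloxy)phenyl]-5-[(tert-butyldimethylsilyl)oxy]-1-[(tert-butyldiphenylsilyl)oxy]-3-methylpentane | CC(C)(C)[Si](OC[C@@H](c1cc(OCc2ccccc2)cc(OCc2ccccc2)c1)[C@](C)(OCOCc1ccccc1)CCO[Si](C)(C)C(C)(C)C)(c1ccccc1)c1ccccc1 | intermediate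
18 | (3R,4R)-3-[(benzyloxy)methoxy]-4-[3,5-bis(benzyloxy)phenyl]-5-[(tert-butyldiphenylsilyl)oxy]-3-methylpentanoic acid | OC(=O)C[C@@](C)(OCOCc1ccccc1)[C@@H](CO[Si](c1ccccc1)(c1ccccc1)C(C)(C)C)c1cc(OCc2ccccc2)cc(OCc2ccccc2)c1 | intermediate
19 | (3R,4R)-3-[(benzyloxy)methoxy]-4-[3,5-bis(benzyloxy)phenyl]-5-[(tert-butyldiphenylsilyl)oxy]-3-methylpentanoic trifluoroacetic anhydride | FC(F)(F)C(=O)OC(=O)C[C@@](C)(OCOCc1ccccc1)[C@@H](CO[Si](c1ccccc1)(c1ccccc1)C(C)(C)C)c1cc(OCc2ccccc2)cc(OCc2ccccc2)c1 | intermediate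
20 | (3R,4R)-3-[(benzyloxy)methoxy]-6,8-bis(benzyloxy)-4-{[(tert-butyldiphenylsilyl)oxy]methyl}-3-methyl-3,4-dihydronaphthalen-1(2H)-one | O=C1C[C@@](C)(OCOCc2ccccc2)[C@@H](CO[Si](c2ccccc2)(c2ccccc2)C(C)(C)C)c2cc(OCc3ccccc3)cc(OCc3ccccc3)c12 | intermediate
21 | (3R,4R)-3-[(benzyloxy)methoxy]-6,8-bis(benzyloxy)-4-(hydroxymethyl)-3-methyl-3,4-dihydronaphthalen-1(2H)-one | O=C1C[C@@](C)(OCOCc2ccccc2)[C@@H](CO)c2cc(OCc3ccccc3)cc(OCc3ccccc3)c12 | intermediate
22 | (1S,2R)-2-[(benzyloxy)methoxy]-5,7-bis(benzyloxy)-2-methyl-4-oxo-1,2,3,4-tetrahydronaphthalene-1-carbaldehyde | O=C1C[C@@](C)(OCOCc2ccccc2)[C@@H](C=O)c2cc(OCc3ccccc3)cc(OCc3ccccc3)c12 | intermediate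
23 | ethyl bromoacetate | CCOC(=O)CBr | starting material
24 | bromo(2-ethoxy-2-oxoethyl)zinc | CCOC(=O)C[Zn]Br | intermediate
25 | ethyl [3,5-bis(benzyloxy)phenyl]acetate | CCOC(=O)Cc1cc(OCc2ccccc2)cc(OCc2ccccc2)c1 | intermediate
26 | 2-[3,5-bis(benzyloxy)phenyl]-N-methoxy-N-methylacetamide | CON(C)C(=O)Cc1cc(OCc2ccccc2)cc(OCc2ccccc2)c1 | intermediate
27 | 2-[3,5-bis(benzyloxy)-2-iodophenyl]-N-methoxy-N-methylacetamide | CON(C)C(=O)Cc1cc(OCc2ccccc2)cc(OCc2ccccc2)c1I | intermediate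
28 | methyl 3-oxobutanoate (methyl acetoacetate) | COC(=O)CC(C)=O | starting material
29 | lithium sodium dianion of methyl 3-oxobutanoate | [Na+].[Li+].COC(=O)[CH-]C(=O)[CH2-] | intermediate
30 | methyl 6-[3,5-bis(benzyloxy)-2-iodophenyl]-3,5-dioxohexanoate | COC(=O)CC(=O)CC(=O)Cc1cc(OCc2ccccc2)cc(OCc2ccccc2)c1I | intermediate
31 | 6-{[3,5-bis(benzyloxy)-2-iodophenyl]methyl}-4-hydroxy-2H-pyran-2-one | O=c1cc(O)cc(Cc2cc(OCc3ccccc3)cc(OCc3ccccc3)c2I)o1 | intermediate
32 | sodium 6-{[3,5-bis(benzyloxy)-2-iodophenyl]methyl}-2-oxo-2H-pyran-4-olate | [Na+].[O-]c1cc(=O)oc(Cc2cc(OCc3ccccc3)cc(OCc3ccccc3)c2I)c1 | intermediate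
33 | sodium 6-{[3,5-bis(benzyloxy)-2-lithiophenyl]methyl}-2-oxo-2H-pyran-4-olate | [Na+].[O-]c1cc(=O)oc(Cc2cc(OCc3ccccc3)cc(OCc3ccccc3)c2[Li])c1 | intermediate
34 | sodium 6-{[3,5-bis(benzyloxy)-2-(dichlorocerio)phenyl]methyl}-2-oxo-2H-pyran-4-olate | [Na+].[O-]c1cc(=O)oc(Cc2cc(OCc3ccccc3)cc(OCc3ccccc3)c2[Ce](Cl)Cl)c1 | intermediate
35 | (3R,4R)-3-[(benzyloxy)methoxy]-6,8-bis(benzyloxy)-4-[{2,4-bis(benzyloxy)-6-[(4-hydroxy-2-oxo-2H-pyran-6-yl)methyl]phenyl}(hydroxy)methyl]-3-methyl-3,4-dihydronaphthalen-1(2H)-one, both carbinol epimers | O=C1C[C@@](C)(OCOCc2ccccc2)[C@@H](C(O)c2c(OCc3ccccc3)cc(OCc3ccccc3)cc2Cc2cc(O)cc(=O)o2)c2cc(OCc3ccccc3)cc(OCc3ccccc3)c12 | intermediate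
36 | (3R,4S)-3-[(benzyloxy)methoxy]-6,8-bis(benzyloxy)-4-{2,4-bis(benzyloxy)-6-[(4-hydroxy-2-oxo-2H-pyran-6-yl)methyl]benzoyl}-3-methyl-3,4-dihydronaphthalen-1(2H)-one | O=C1C[C@@](C)(OCOCc2ccccc2)[C@@H](C(=O)c2c(OCc3ccccc3)cc(OCc3ccccc3)cc2Cc2cc(O)cc(=O)o2)c2cc(OCc3ccccc3)cc(OCc3ccccc3)c12 | intermediate
37 | (3R,4S)-4-{2,4-dihydroxy-6-[(4-hydroxy-2-oxo-2H-pyran-6-yl)methyl]benzoyl}-3,6,8-trihydroxy-3-methyl-3,4-dihydronaphthalen-1(2H)-one | C[C@@]1(O)CC(=O)c2c(O)cc(O)cc2[C@@H]1C(=O)c1c(O)cc(O)cc1Cc1cc(O)cc(=O)o1 | target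

**Step count and risks**
Total: 24 steps. Longest linear sequence: 15 steps (steps 5 to 16, then 22 to 24).

Most likely to fail, step 22 (the union). The hindered aryl-cerium may enolise aldehyde 22 or trigger loss of the β-alkoxy group instead of adding. The fallback replaces the basic aryl-metal by a Nozaki–Hiyama–Kishi coupling and sets out from 31 and 22. Mitsunobu benzylation of 31 (BnOH, PPh3, diisopropyl azodicarboxylate) gives 4-(benzyloxy)-6-{[3,5-bis(benzyloxy)-2-iodophenyl]methyl}-2H-pyran-2-one F1. CrCl2 with NiCl2 (2 mol %) in DMF/DMSO joins F1 and 22 without base to the carbinol (3R,4R)-3-[(benzyloxy)methoxy]-6,8-bis(benzyloxy)-4-[{2,4-bis(benzyloxy)-6-{[4-(benzyloxy)-2-oxo-2H-pyran-6-yl]methyl}phenyl}(hydroxy)methyl]-3-methyl-3,4-dihydronaphthalen-1(2H)-one F2. Dess–Martin oxidation gives the ketone (3R,4S)-3-[(benzyloxy)methoxy]-6,8-bis(benzyloxy)-4-{2,4-bis(benzyloxy)-6-{[4-(benzyloxy)-2-oxo-2H-pyran-6-yl]methyl}benzoyl}-3-methyl-3,4-dihydronaphthalen-1(2H)-one F3, and hydrogenolysis (H2, Pd/C) of F3 rejoins the route at 37.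

Second, step 14 (Friedel–Crafts ring closure). The trifluoroacetic acid set free may cleave the acetal or ionise the tertiary C–O bond. The fallback closes the ring by an anionic Parham cyclisation and sets out from 18. N-Bromosuccinimide in MeCN at 0 °C brominates the ring ortho to the side chain to give (3R,4R)-3-[(benzyloxy)methoxy]-4-[3,5-bis(benzyloxy)-2-bromophenyl]-5-[(tert-butyldiphenylsilyl)oxy]-3-methylpentanoic acid F4. Carbodiimide coupling with MeNH(OMe) gives (3R,4R)-3-[(benzyloxy)methoxy]-4-[3,5-bis(benzyloxy)-2-bromophenyl]-5-[(tert-butyldiphenylsilyl)oxy]-N-methoxy-N,3-dimethylpentanamide F5. t-BuLi (2 equiv, THF, −100 °C) effects bromine–lithium exchange and the aryllithium closes onto the Weinreb amide, rejoining the route at 20.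

Third, step 10 (epoxide opening). Magnesium salts may open the epoxide at the tertiary carbon or rearrange it before the aryl copper species attacks. The fallback makes the wanted carbon the electronically preferred SN2 site and sets out from 13. TEMPO with PhI(OAc)2 in MeCN/H2O gives (2R,3R)-3-{2-[(tert-butyldimethylsilyl)oxy]ethyl}-3-methyloxirane-2-carboxylic acid F6, and Me3SiCHN2 gives methyl (2R,3R)-3-{2-[(tert-butyldimethylsilyl)oxy]ethyl}-3-methyloxirane-2-carboxylate F7. The cuprate from 14 and CuBr·SMe2 attacks the α-carbon of the glycidic ester with inversion to give methyl (2S,3R)-2-[3,5-bis(benzyloxy)phenyl]-5-[(tert-butyldimethylsilyl)oxy]-3-hydroxy-3-methylpentanoate F8. LiAlH4 in THF at 0 °C reduces the ester and the route is rejoined at 15.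

**Further compounds**
F1 | step 22 | 4-(benzyloxy)-6-{[3,5-bis(benzyloxy)-2-iodophenyl]methyl}-2H-pyran-2-one | O=c1cc(OCc2ccccc2)cc(Cc2cc(OCc3ccccc3)cc(OCc3ccccc3)c2I)o1
F2 | step 22 | (3R,4R)-3-[(benzyloxy)methoxy]-6,8-bis(benzyloxy)-4-[{2,4-bis(benzyloxy)-6-{[4-(benzyloxy)-2-oxo-2H-pyran-6-yl]methyl}phenyl}(hydroxy)methyl]-3-methyl-3,4-dihydronaphthalen-1(2H)-one, both carbinol epimers | O=C1C[C@@](C)(OCOCc2ccccc2)[C@@H](C(O)c2c(OCc3ccccc3)cc(OCc3ccccc3)cc2Cc2cc(OCc3ccccc3)cc(=O)o2)c2cc(OCc3ccccc3)cc(OCc3ccccc3)c12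
F3 | step 22 | (3R,4S)-3-[(benzyloxy)methoxy]-6,8-bis(benzyloxy)-4-{2,4-bis(benzyloxy)-6-{[4-(benzyloxy)-2-oxo-2H-pyran-6-yl]methyl}benzoyl}-3-methyl-3,4-dihydronaphthalen-1(2H)-one | O=C1C[C@@](C)(OCOCc2ccccc2)[C@@H](C(=O)c2c(OCc3ccccc3)cc(OCc3ccccc3)cc2Cc2cc(OCc3ccccc3)cc(=O)o2)c2cc(OCc3ccccc3)cc(OCc3ccccc3)c12
F4 | step 14 | (3R,4R)-3-[(benzyloxy)methoxy]-4-[3,5-bis(benzyloxy)-2-bromophenyl]-5-[(tert-butyldiphenylsilyl)oxy]-3-methylpentanoic acid | OC(=O)C[C@@](C)(OCOCc1ccccc1)[C@@H](CO[Si](c1ccccc1)(c1ccccc1)C(C)(C)C)c1cc(OCc2ccccc2)cc(OCc2ccccc2)c1Br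
F5 | step 14 | (3R,4R)-3-[(benzyloxy)methoxy]-4-[3,5-bis(benzyloxy)-2-bromophenyl]-5-[(tert-butyldiphenylsilyl)oxy]-N-methoxy-N,3-dimethylpentanamide | CON(C)C(=O)C[C@@](C)(OCOCc1ccccc1)[C@@H](CO[Si](c1ccccc1)(c1ccccc1)C(C)(C)C)c1cc(OCc2ccccc2)cc(OCc2ccccc2)c1Br
F6 | step 10 | (2R,3R)-3-{2-[(tert-butyldimethylsilyl)oxy]ethyl}-3-methyloxirane-2-carboxylic acid | OC(=O)[C@@H]1O[C@]1(C)CCO[Si](C)(C)C(C)(C)C
F7 | step 10 | methyl (2R,3R)-3-{2-[(tert-butyldimethylsilyl)oxy]ethyl}-3-methyloxirane-2-carboxylate | COC(=O)[C@@H]1O[C@]1(C)CCO[Si](C)(C)C(C)(C)C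
F8 | step 10 | methyl (2S,3R)-2-[3,5-bis(benzyloxy)phenyl]-5-[(tert-butyldimethylsilyl)oxy]-3-hydroxy-3-methylpentanoate | COC(=O)[C@@H](c1cc(OCc2ccccc2)cc(OCc2ccccc2)c1)[C@](C)(O)CCO[Si](C)(C)C(C)(C)C
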